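Moles per litre per second is the unit in which I read these runs. If dissolving is the slow step, a fixed solubility and a fixed dissolution coefficient give Q a fixed rate in that unit while solid is left, whatever the charge.

in all of them: E 0.108 M
- west: G 0.013 M; run made earlier
- east: G 0.020 M; run made earlier
- flask: G 0.027 M; time 2.0 min

| west: time / s | west: Q / % | east: time / s | east: Q / % |
|---|---|---|---|
| 12.0 | 12 | 12.0 | 14 |
| 25.0 | 27 | 25.0 | 27 |
| 40.0 | 33 | 40.0 | 32 |
| 50.0 | 39 | 50.0 | 41 |
| 60.0 | 44 | 60.0 | 43 |
| 80.0 | 53 | 80.0 | 48 |

(standard deviation of a reading: 2 percentage points)

- G is a solid; its amount is given per volume of the solution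
- what was read earlier has a scatter of 2 percentage points, one standard deviation
- at the start none of G is in solution

* Q at 2.0 min, in percent of the G charged
* the change that raises the amount of Q at 2.0 min, in percent of the G charged most ("none" if none brings more than 2 percentage points) (birch / oak / elm / none)
* amount of Q at 2.0 min, in percent of the G charged, after birch

- birch: doubling the amount of E, all else as stated
- oak: doubling the solubility of G, all else as stated
- elm: doubling the dissolution coefficient of G, all else as stated

By 80.0 s, west has made Q at 8.61 × 10⁻⁵ M s⁻¹ on average and east at 1.20 × 10⁻⁴ M s⁻¹. East is faster by a factor of 1.39, against 1.54 in charge. As a reading, then, the rate follows the charge, so I take [G] in solution as the concentration that sets the order. With [E] taken as steady, this is a pseudo-first-order picture, so I carry one number. The run constant is the logarithm of G charged over G not yet turned into Q, divided by the time. East, nearest in charge, reads 0.00817 s⁻¹.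

Now the settings, one after the other. If [G] in solution follows the flask's charge, the constant stands and I commit to 62.5% at 2.0 min. Elm speeds dissolving, which the rate ratio above doesn't show as the slow step, so I expect little. I expect oak to count if 0.027 M lies above the solubility. Up to 0.020 M the rate still rises with the charge, so I expect a small gain. Birch doubles [E]. If the order in [E] is first, the constant doubles and Q reaches 85.9%, which is more, so I choose birch.

The forecast differs from me, with 60%, elm as best and 63% after birch, holding that “dissolution looks rate-limiting”.

The flask gives 55.8%, and birch is best with 70.5%, a gain of 15 percentage points against 2.8 points for oak and 1.1 points for elm.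

    G ⇌ X, rate k1*(cs1 - [X]) while solid is left; crystals form when [X] > cs1 (solubility = 21.0 mM, k = 0.310 s⁻¹)
    X + E → Q (k = 0.140 L mol⁻¹ s⁻¹)
    2 E → D (k = 0.0787 L mol⁻¹ s⁻¹)

The flask's own run constant at 2.0 min is 0.00680 s⁻¹, lower than the reading from east. At 2.00 min the flask has 28% of its E left, Q has taken up 13.9% of the E charged, and D stands at 0.0316 M. At 0.068 M of G and the same time, the carried constant still says 62.5%, and that neighbour flask holds 25.6% of Q with 43.9% of its G undissolved.

The readings stem from a simulated flask on assumed constants, and the scatter is random.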